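**Retrosynthetic overview**
- Target ⇒ twofold aryl–prenyl cross-coupling on the 3,5-dibromo-4-methoxybenzoate of (R)-terpinen-4-ol ⇒ lithium (R)-terpinen-4-olate + aroyl chloride.
- (R)-Terpinen-4-ol ⇒ key disconnection C3–C4. In an acyclic keto allylic carbonate the carbonate-bearing CH2 (an electrophile) is converted by enantioselective Cu–B SN2′ substitution into the nucleophilic end of an allylboron, which then adds to the isopropyl ketone (also an electrophile). This one event closes the ring, makes the quaternary carbinol and relays the C–B configuration to the carbinol carbon.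
- Keto carbonate ⇒ Meinwald rearrangement of the 6,7-epoxide of geranyl methyl carbonate ⇒ geraniol.
- Ring order: the benzene ring is bought; the cyclohexene is the only ring formed (step 4).

Assumption: the target stereodescriptor is read as R at the carbinol carbon, and the ligand enantiomer in step 4 is the one that gives (R)-5; its sense is verified at 7 against (−)-(R)-terpinen-4-ol, and 11 is recrystallised if the er needs upgrading.

**Step 1**
Reactants: 1 geraniol [(2E)-3,7-dimethylocta-2,6-dien-1-ol]
Product: 2 (2E)-3,7-dimethylocta-2,6-dien-1-yl methyl carbonate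
Conditions: ClCO2Me (1.3 equiv), pyridine, CH2Cl2, 0 °C → rt
Reagents that add atoms: methyl chloroformate, COC(=O)Cl
Why: Pyridine-mediated O-acylation of the primary allylic alcohol with a chloroformate is fast, leaves both trisubstituted alkenes untouched and creates no stereocentre.

**Step 2**
Reactants: 2 (2E)-3,7-dimethylocta-2,6-dien-1-yl methyl carbonate
Product: 3 (2E)-5-(3,3-dimethyloxiran-2-yl)-3-methylpent-2-en-1-yl methyl carbonate (racemic)
Conditions: mCPBA (1.05 equiv), CH2Cl2, 0 °C
Reagents that add atoms: mCPBA, OOC(=O)c1cccc(Cl)c1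
Why: Prilezhaev epoxidation occurs at the electron-rich distal alkene because the 2,3-alkene is deactivated by the allylic carbonate; the new epoxide stereocentre is racemic and is erased in step 3.

**Step 3**
Reactants: 3 (2E)-5-(3,3-dimethyloxiran-2-yl)-3-methylpent-2-en-1-yl methyl carbonate
Product: 4 (2E)-3,7-dimethyl-6-oxooct-2-en-1-yl methyl carbonate
Conditions: BF3·OEt2 (0.2 equiv), CH2Cl2, −40 → 0 °C, short contact time
Reagents that add atoms: none
Why: Meinwald rearrangement: Lewis-acid opening at the tertiary epoxide carbon and 1,2-hydride shift give the isopropyl ketone, while the electron-poor carbonate-bearing alkene is a poor nucleophile for cation–olefin cyclisation; no stereocentre remains.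

**Step 4**
Reactants: 4 (2E)-3,7-dimethyl-6-oxooct-2-en-1-yl methyl carbonate
Product: 7 (R)-terpinen-4-ol [(1R)-4-methyl-1-(propan-2-yl)cyclohex-3-en-1-ol], via allylboronate 5 (not isolated), via borate ester 6 (not isolated)
Conditions: Cu(OTf)2 (5 mol%), enantiopure sulfonate-bearing imidazolinium salt (chiral NHC precursor, 6 mol%), NaOMe (20 mol%), B2pin2 (1.3 equiv), DME, −30 °C; then filter (Celite), PhMe, 70 °C; H2O work-up
Reagents that add atoms: none
Why: Proposed new method: NHC–Cu-catalysed enantioselective SN2′ boryl substitution of the E-trisubstituted allylic carbonate (a known reaction type that places boron on the methyl-bearing carbon under catalyst control) inverts the polarity of the allyl unit and gives the tertiary allylboronate (R)-5, whose CH2 terminus (the former carbonate carbon) then adds to the tethered ketone in an intramolecular carbonyl allylboration (closest known type); attack through the other allyl terminus would need a cyclobutane, and the closed B–O-bridged six-membered transition state is forced by the two-carbon tether into a boat (bicyclo[2.2.2]-like) array with B and O on the same face, so the R C–B centre is relayed to the R carbinol while the cyclohexene with its ring-enforced cis alkene forms in the same event.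

**Step 5**
Reactants: 7 (R)-terpinen-4-ol; 8 3,5-dibromo-4-methoxybenzoic acid
Product: 11 (1R)-4-methyl-1-(propan-2-yl)cyclohex-3-en-1-yl 3,5-dibromo-4-methoxybenzoate, via lithium alkoxide 9 (not isolated), via acid chloride 10 (not isolated)
Conditions: 8, (COCl)2, cat. DMF, CH2Cl2, rt, evaporate; 7, nBuLi (1.0 equiv), THF, −78 °C; then 10, −78 °C → rt
Reagents that add atoms: none
Why: O-acylation of a preformed lithium tertiary alkoxide by an aroyl chloride overcomes the poor nucleophilicity of the hindered alcohol and avoids acid that would ionise the tertiary centre or shift the ring alkene (which would racemise it); the stereocentre is untouched.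

**Step 6**
Reactants: 11 (1R)-4-methyl-1-(propan-2-yl)cyclohex-3-en-1-yl 3,5-dibromo-4-methoxybenzoate
Product: 12 (1R)-4-methyl-1-(propan-2-yl)cyclohex-3-en-1-yl 4-methoxy-3,5-bis(3-methylbut-2-en-1-yl)benzoate
Conditions: tributyl(3-methylbut-2-en-1-yl)stannane (2.6 equiv), Pd(PPh3)4 (8 mol%), DMF, 95 °C
Reagents that add atoms: tributyl(3-methylbut-2-en-1-yl)stannane, CCCC[Sn](CCCC)(CCCC)CC=C(C)C
Why: Twofold Stille coupling: zerovalent palladium inserts into each aryl C–Br bond, the allylic stannane transmetalates and reductive elimination at the less hindered allyl terminus gives the linear prenyl groups, while the hindered homoallylic tertiary ester and the stereocentre are inert.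

**Compound list**
1 | geraniol, (2E)-3,7-dimethylocta-2,6-dien-1-ol | OC/C=C(\C)CCC=C(C)C | starting material
2 | (2E)-3,7-dimethylocta-2,6-dien-1-yl methyl carbonate | COC(=O)OC/C=C(\C)CCC=C(C)C | intermediate
3 | (2E)-5-(3,3-dimethyloxiran-2-yl)-3-methylpent-2-en-1-yl methyl carbonate (racemic) | COC(=O)OC/C=C(\C)CCC1OC1(C)C | intermediate
4 | (2E)-3,7-dimethyl-6-oxooct-2-en-1-yl methyl carbonate | COC(=O)OC/C=C(\C)CCC(=O)C(C)C | intermediate
5 | (6R)-2,6-dimethyl-6-(4,4,5,5-tetramethyl-1,3,2-dioxaborolan-2-yl)oct-7-en-3-one | C=C[C@@](C)(B1OC(C)(C)C(C)(C)O1)CCC(=O)C(C)C | intermediate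
6 | 4,4,5,5-tetramethyl-2-{[(1R)-4-methyl-1-(propan-2-yl)cyclohex-3-en-1-yl]oxy}-1,3,2-dioxaborolane | CC1(C)OB(O[C@@]2(C(C)C)CC=C(C)CC2)OC1(C)C | intermediate
7 | (R)-terpinen-4-ol, (1R)-4-methyl-1-(propan-2-yl)cyclohex-3-en-1-ol | O[C@@]1(C(C)C)CC=C(C)CC1 | intermediate
8 | 3,5-dibromo-4-methoxybenzoic acid | COc1c(Br)cc(cc1Br)C(=O)O | starting material
9 | lithium (1R)-4-methyl-1-(propan-2-yl)cyclohex-3-en-1-olate | [Li+].[O-][C@@]1(C(C)C)CC=C(C)CC1 | intermediate
10 | 3,5-dibromo-4-methoxybenzoyl chloride | COc1c(Br)cc(cc1Br)C(Cl)=O | intermediate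
11 | (1R)-4-methyl-1-(propan-2-yl)cyclohex-3-en-1-yl 3,5-dibromo-4-methoxybenzoate | COc1c(Br)cc(cc1Br)C(=O)O[C@@]2(C(C)C)CC=C(C)CC2 | intermediate
12 | (1R)-4-methyl-1-(propan-2-yl)cyclohex-3-en-1-yl 4-methoxy-3,5-bis(3-methylbut-2-en-1-yl)benzoate | COc1c(CC=C(C)C)cc(C(=O)O[C@@]2(C(C)C)CC=C(C)CC2)cc1CC=C(C)C | target

**Totals**
Total step count: 6. Longest linear sequence: 6 (geraniol 1 → 12).

**Steps most likely to fail, with fallbacks**

Step 4. The thermal ring-closing allylboration through a boat transition state has no direct precedent; the boronate may fail to cyclise, or copper-mediated side reactions at the ketone may compete. The fallback sets out from 4 and returns at 7. Ketone 4 is allylated intermolecularly with B-allyl-1,3,2-dioxaborinane under (S)- or (R)-3,3′-dibromo-BINOL catalysis, the enantiomer being chosen to give the R alcohol. This yields (2E,6R)-6-hydroxy-3-methyl-6-(propan-2-yl)nona-2,8-dien-1-yl methyl carbonate F1. Ring-closing metathesis with second-generation Grubbs catalyst RuCl2(=CHPh)(PCy3)(H2IMes) in CH2Cl2 at 40 °C then joins the terminal allyl group to the trisubstituted alkene, expelling the carbonate-bearing end and giving 7.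

Step 3. The tertiary cation can be diverted into cation–olefin cyclisation, fluorohydrin formation or an alkyl shift instead of the hydride shift. The fallback sets out from 3 and returns at 4, building the isopropyl ketone by C–C bond formation instead of rearrangement. Epoxide 3 is cleaved with H5IO6 in THF/H2O to the aldehyde (2E)-3-methyl-6-oxohex-2-en-1-yl methyl carbonate F2. Addition of iPrMgCl at −78 °C (aldehyde far faster than carbonate) gives (2E)-6-hydroxy-3,7-dimethyloct-2-en-1-yl methyl carbonate F3. Dess–Martin oxidation then gives 4.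

Step 6. Two couplings next to the methoxy group are needed, and prenyl transfer may give some branched (reverse-prenyl) product. The fallback sets out from 11 and returns at 12, installing the prenyl groups in two stages so that allyl-transfer regiochemistry no longer matters. Twofold Stille allylation of 11 with Bu3SnCH2CH=CH2 and Pd(PPh3)4 gives (1R)-4-methyl-1-(propan-2-yl)cyclohex-3-en-1-yl 4-methoxy-3,5-di(prop-2-en-1-yl)benzoate F4. Olefin cross-metathesis of both terminal allyl groups with excess 2-methylbut-2-ene and RuCl2(=CHPh)(PCy3)(H2IMes) (the trisubstituted ring alkene does not react) gives 12.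

**Further compounds**
F1 | step 4 | (2E,6R)-6-hydroxy-3-methyl-6-(propan-2-yl)nona-2,8-dien-1-yl methyl carbonate | COC(=O)OC/C=C(\C)CC[C@](O)(C(C)C)CC=C
F2 | step 3 | (2E)-3-methyl-6-oxohex-2-en-1-yl methyl carbonate | COC(=O)OC/C=C(\C)CCC=O
F3 | step 3 | (2E)-6-hydroxy-3,7-dimethyloct-2-en-1-yl methyl carbonate (racemic) | COC(=O)OC/C=C(\C)CCC(O)C(C)C
F4 | step 6 | (1R)-4-methyl-1-(propan-2-yl)cyclohex-3-en-1-yl 4-methoxy-3,5-di(prop-2-en-1-yl)benzoate | COc1c(CC=C)cc(cc1CC=C)C(=O)O[C@@]2(C(C)C)CC=C(C)CC2
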